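**Plan**

- Retrosynthesis: the two N–CH2 bonds are cut first (double N-alkylation with 1,4-diiodobutane), then the O-acetyl and C5–Cl bonds. This leaves a monomeric (7S)-isoquinolin-6(7H)-one whose O7 and O8 are tied in a pivalaldehyde acetal.
- In this 8-O-alkyl form the carbocycle C4a–C5–C6–C7–C8–C8a is a 6,6-disubstituted cyclohexa-2,4-dienone, the closed valence isomer of a dienylketene (C6 ketene carbon, C7 enediol terminus). Cutting C6–C7 (retro-6π) and C5–C4a (retro-Wolff) gives a 4-diazoacetylpyridine that carries a dioxole on C8a.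
- Further cuts: C8a–C8 (Suzuki coupling with a lactate-derived ketene acetal phosphate) and C3–C9 (Suzuki coupling with a dienylboronate), both on methyl 2-bromo-5-chloropyridine-4-carboxylate.
- Forward: side chain, two pyridine couplings, diazoketone. The carbocycle then closes in one operation on the finished pyridine. Chlorination, N,N'-linking (which also releases the acetal) and acetylation finish the route.
- Stereochemistry: C13 comes from (S)-2-methylbutan-1-ol. C7 comes from (S)-lactic acid by self-regeneration of stereocentres: the tert-butyl acetal carbon is the only stereocentre of the dioxole and steers ring closure to its opposite face. Alkene geometry comes from the Wittig and Takai olefinations.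

Key step: step 10

Remark: azaphilone numbering (C1, N2, C3, C4, C4a, C5–C8, C8a; side chain from C9) is used for all intermediates; the SMILES defines the target as the (7S,7'S,13S,13'S) isomer; compound 5 is taken as a catalogue pyridine.

**Route**

Step 1
Reactants: 1 (S)-2-methylbutan-1-ol
Product: 2 (S)-2-methylbutanal
Conditions: TEMPO (5 mol %), PhI(OAc)2, CH2Cl2, 25 °C; solution used directly
Reagents that add atoms: none
Why: Piancatelli–Margarita oxidation stops at the aldehyde under neutral conditions, so the α-stereocentre taken from commercial 1 should not epimerise.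

Step 2
Reactants: 2 (S)-2-methylbutanal
Product: 3 (2E,4S)-2,4-dimethylhex-2-enal
Conditions: Ph3P=C(Me)CHO, PhMe, 80 °C
Reagents that add atoms: 2-(triphenylphosphoranylidene)propanal, CC(C=O)=P(c1ccccc1)(c1ccccc1)c1ccccc1
Why: Wittig olefination with the stabilised formyl ylide should give the (E)-trisubstituted enal under neutral, salt-free conditions that do not enolise the α-branched aldehyde.

Step 3
Reactants: 3 (2E,4S)-2,4-dimethylhex-2-enal
Product: 4 2-[(1E,3E,5S)-3,5-dimethylhepta-1,3-dien-1-yl]-4,4,5,5-tetramethyl-1,3,2-dioxaborolane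
Conditions: Cl2CHBpin, CrCl2 (8 equiv), LiI, THF, 25 °C
Reagents that add atoms: 2-(dichloromethyl)-4,4,5,5-tetramethyl-1,3,2-dioxaborolane, ClC(Cl)B1OC(C)(C)C(C)(C)O1
Why: Takai–Utimoto boryl olefination (gem-dichromium reagent from Cl2CHBpin and CrCl2) converts aldehydes, enals included, into (E)-alkenyl pinacol boronates, which sets the C9=C10 geometry without touching C13.

Step 4
Reactants: 4 dienyl pinacol boronate; 5 methyl 2-bromo-5-chloropyridine-4-carboxylate
Product: 6 methyl 5-chloro-2-[(1E,3E,5S)-3,5-dimethylhepta-1,3-dien-1-yl]pyridine-4-carboxylate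
Conditions: Pd(dppf)Cl2 (5 mol %), K3PO4, PhMe/H2O, 60 °C
Reagents that add atoms: none
Why: Suzuki–Miyaura coupling should take place only at the C–Br bond (alpha to nitrogen and far more reactive than the C–Cl bond) with retention of the diene geometry.

Step 5
Reactants: 7 (S)-lactic acid; 8 pivalaldehyde
Product: 9 (2S,5S)-2-tert-butyl-5-methyl-1,3-dioxolan-4-one (cis)
Conditions: TsOH·H2O (cat.), H2SO4 (cat.), pentane, reflux, Dean–Stark; crystallisation at −78 °C
Reagents that add atoms: none
Why: Seebach acetalisation under thermodynamic control gives mainly the cis acetal, purified by low-temperature crystallisation, so the lactate centre fixes the configuration of the acetal carbon (first half of self-regeneration of stereocentres).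

Step 6
Reactants: 9 (2S,5S)-2-tert-butyl-5-methyl-1,3-dioxolan-4-one
Product: 11 (2S)-2-tert-butyl-5-methyl-1,3-dioxol-4-yl diphenyl phosphate, via potassium dioxolenolate 10 (not isolated)
Conditions: KN(SiMe3)2, THF/HMPA, −78 °C; then (PhO)2P(O)Cl, −78 → 0 °C
Reagents that add atoms: diphenyl chlorophosphate, O=P(Cl)(Oc1ccccc1)Oc1ccccc1; potassium bis(trimethylsilyl)amide, C[Si](C)(C)[N-][Si](C)(C)C.[K+] (potassium retained in 10 only)
Why: O-phosphorylation of a lactone potassium enolate (ketene acetal phosphate formation) is standard; C5 of the dioxolanone becomes trigonal while the acetal carbon keeps the stereochemical information.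

Step 7
Reactants: 6 methyl 5-chloro-2-dienylpyridine-4-carboxylate; 11 dioxolyl diphenyl phosphate
Product: 13 methyl 5-[(2S)-2-tert-butyl-5-methyl-1,3-dioxol-4-yl]-2-[(1E,3E,5S)-3,5-dimethylhepta-1,3-dien-1-yl]pyridine-4-carboxylate, via pyridylboronate 12 (not isolated)
Conditions: B2pin2, Pd2(dba)3 (2 mol %), XPhos (8 mol %), KOAc, 1,4-dioxane, 90 °C; then 11, aq. K3PO4, 60 °C
Reagents that add atoms: bis(pinacolato)diboron, CC1(C)OB(OC1(C)C)B1OC(C)(C)C(C)(C)O1 (boron retained in 12 only)
Why: One-pot Miyaura borylation of the aryl chloride followed by Suzuki–Miyaura coupling with a lactone-derived ketene acetal phosphate, an established electrophile class, should join C8a to C8 without affecting the acetal centre or the diene.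

Step 8
Reactants: 13 methyl ester
Product: 14 5-[(2S)-2-tert-butyl-5-methyl-1,3-dioxol-4-yl]-2-[(1E,3E,5S)-3,5-dimethylhepta-1,3-dien-1-yl]pyridine-4-carboxylic acid
Conditions: LiOH, THF/MeOH/H2O, 25 °C; then AcOH to pH 5
Reagents that add atoms: lithium hydroxide, [Li+].[OH-]
Why: Saponification of the methyl ester is routine, the enediol acetal being stable to base, and the work-up is held at pH 5 to spare it.

Step 9
Reactants: 14 pyridine-4-carboxylic acid
Product: 16 2-diazo-1-{5-[(2S)-2-tert-butyl-5-methyl-1,3-dioxol-4-yl]-2-[(1E,3E,5S)-3,5-dimethylhepta-1,3-dien-1-yl]pyridin-4-yl}ethan-1-one, via acid chloride 15 (not isolated)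
Conditions: Me2C=C(Cl)NMe2, CH2Cl2, 0 °C; then CH2N2, Et3N, Et2O, 0 → 25 °C
Reagents that add atoms: diazomethane, C=[N+]=[N-]; 1-chloro-N,N,2-trimethylprop-1-en-1-amine, CC(C)=C(Cl)N(C)C (chlorine retained in 15 only)
Why: Neutral acid chloride formation with the Ghosez chloroenamine followed by acylation of diazomethane (first stage of an Arndt–Eistert sequence, Et3N as HCl scavenger) should give the diazomethyl ketone without exposing the acetal to acid.

Step 10
Reactants: 16 diazomethyl ketone
Product: 18 (7S)-7,8-[(R)-2,2-dimethylpropylidenedioxy]-7-methyl-3-[(1E,3E,5S)-3,5-dimethylhepta-1,3-dien-1-yl]isoquinolin-6(7H)-one, via pyridylketene 17 (not isolated)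
Conditions: AgO2CPh (0.1 equiv), Et3N (1 equiv), THF (0.01 M), ultrasound, 45 °C, dark
Reagents that add atoms: none
Why: Proposed new method: univalent silver triggers loss of N2 from 16 and Wolff rearrangement, in which the pyridine carbon C4a migrates from the carbonyl carbon C6 to the diazo carbon C5 (new C5–C4a bond) to give pyridylketene 17, whose C6=C5, C4a=C8a and C8=C7 π bonds form a (Z)-hexatriene that closes thermally (new C6–C7 bond). The closest known reaction type is the Wolff rearrangement/6π-electrocyclisation benzannulation of o-alkenylaryl and dienyl diazoketones, run under the silver benzoate, triethylamine and ultrasound conditions of tandem Wolff/Cope rearrangements, and the ring-forming half is the thermal reverse of the Barton–Quinkert opening of o-quinol acetates; new here are the fully substituted enediol terminus and the partial dearomatisation of the pyridine. The carbocycle C4a–C5–C6–C7–C8–C8a closes by a disrotatory 6π-electrocyclisation, equivalent in polar terms to C-acylation of the electron-rich enediol acetal carbon C7 by the ketene carbon C6, and the product is stabilised as a push–pull 8-alkoxyisoquinolin-6(7H)-one, the chromophore of 8-O-alkylated sclerotioramines. The only new stereocentre, C7, is controlled by the acetal carbon: C6 should approach the planar dioxole from the face opposite the tert-butyl group, as electrophiles do with Seebach dioxolanone enolates, so that C6 takes the place of the former lactate hydrogen with retention and C7 becomes S. The step needs Wolff rearrangement to win over carbenoid addition to the dioxole alkene (silver catalysis in place of rhodium or copper carbenoid catalysts, s-Z diazoketone), C- over O-acylation (the pericyclic closure gives the C–C bond directly, O-attack is reversible) and ring closure over ketene dimerisation (high dilution, no nucleophile present).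

Step 11
Reactants: 18 tricyclic acetal
Product: 19 (7S)-5-chloro-7,8-[(R)-2,2-dimethylpropylidenedioxy]-7-methyl-3-[(1E,3E,5S)-3,5-dimethylhepta-1,3-dien-1-yl]isoquinolin-6(7H)-one
Conditions: NCS (1.05 equiv), MeCN, 0 → 25 °C
Reagents that add atoms: N-chlorosuccinimide, O=C1CCC(=O)N1Cl
Why: Electrophilic chlorination with NCS should occur at C5, the α-carbon of the push–pull dienone and its most nucleophilic position, as in the chlorination of azaphilone cores; the stereocentres are not involved.

Step 12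
Reactants: 19 chloro acetal (2.2 equiv); 20 1,4-diiodobutane (1 equiv)
Product: 22 2,2'-(butane-1,4-diyl)bis{(7S)-5-chloro-7-hydroxy-7-methyl-3-[(1E,3E,5S)-3,5-dimethylhepta-1,3-dien-1-yl]isoquinoline-6,8(2H,7H)-dione}, via bis-isoquinolinium diiodide 21 (not isolated)
Conditions: MeCN, 70 °C; then H2O, NaHCO3, 25 °C
Reagents that add atoms: water, O
Why: Menshutkin alkylation of the imine-type nitrogen (the nitrogen of a vinylogous 4-alkoxypyridine) by both ends of the primary diiodide gives an 8-alkoxy iminium ether that should lose its acetal carbon as pivalaldehyde on hydrolysis, as 4-alkoxypyridines give N-alkyl-4-pyridones, unveiling the C8 ketone and the C7 hydroxyl with C7 untouched.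

Step 13
Reactants: 22 bis-diol
Product: 23 penazaphilone I
Conditions: Ac2O, DMAP, Et3N, CH2Cl2, 25 °C
Reagents that add atoms: acetic anhydride, CC(=O)OC(C)=O
Why: DMAP-catalysed acetylation of the tertiary C7 alcohols, as used on 7-hydroxyazaphilones, should complete the target without affecting any stereocentre.

**Compound list**

1 | (S)-2-methylbutan-1-ol | CC[C@H](C)CO | starting material
2 | (S)-2-methylbutanal | CC[C@H](C)C=O | intermediate
3 | (2E,4S)-2,4-dimethylhex-2-enal | CC[C@H](C)/C=C(C)/C=O | intermediate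
4 | 2-[(1E,3E,5S)-3,5-dimethylhepta-1,3-dien-1-yl]-4,4,5,5-tetramethyl-1,3,2-dioxaborolane | CC[C@H](C)/C=C(C)/C=C/B1OC(C)(C)C(C)(C)O1 | intermediate
5 | methyl 2-bromo-5-chloropyridine-4-carboxylate | COC(=O)c1cc(Br)ncc1Cl | starting material
6 | methyl 5-chloro-2-[(1E,3E,5S)-3,5-dimethylhepta-1,3-dien-1-yl]pyridine-4-carboxylate | CC[C@H](C)/C=C(C)/C=C/c1cc(C(=O)OC)c(Cl)cn1 | intermediate
7 | (S)-lactic acid | C[C@H](O)C(=O)O | starting material
8 | pivalaldehyde (2,2-dimethylpropanal) | CC(C)(C)C=O | starting material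
9 | (2S,5S)-2-tert-butyl-5-methyl-1,3-dioxolan-4-one (cis) | C[C@@H]1O[C@H](C(C)(C)C)OC1=O | intermediate
10 | potassium (2S)-2-tert-butyl-5-methyl-1,3-dioxol-4-olate | CC1=C([O-])O[C@@H](C(C)(C)C)O1.[K+] | intermediate
11 | (2S)-2-tert-butyl-5-methyl-1,3-dioxol-4-yl diphenyl phosphate | CC1=C(OP(=O)(Oc2ccccc2)Oc2ccccc2)O[C@@H](C(C)(C)C)O1 | intermediate
12 | methyl 2-[(1E,3E,5S)-3,5-dimethylhepta-1,3-dien-1-yl]-5-(4,4,5,5-tetramethyl-1,3,2-dioxaborolan-2-yl)pyridine-4-carboxylate | CC[C@H](C)/C=C(C)/C=C/c1cc(C(=O)OC)c(B2OC(C)(C)C(C)(C)O2)cn1 | intermediate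
13 | methyl 5-[(2S)-2-tert-butyl-5-methyl-1,3-dioxol-4-yl]-2-[(1E,3E,5S)-3,5-dimethylhepta-1,3-dien-1-yl]pyridine-4-carboxylate | CC[C@H](C)/C=C(C)/C=C/c1cc(C(=O)OC)c(cn1)C1=C(C)O[C@H](C(C)(C)C)O1 | intermediate
14 | 5-[(2S)-2-tert-butyl-5-methyl-1,3-dioxol-4-yl]-2-[(1E,3E,5S)-3,5-dimethylhepta-1,3-dien-1-yl]pyridine-4-carboxylic acid | CC[C@H](C)/C=C(C)/C=C/c1cc(C(=O)O)c(cn1)C1=C(C)O[C@H](C(C)(C)C)O1 | intermediate
15 | 5-[(2S)-2-tert-butyl-5-methyl-1,3-dioxol-4-yl]-2-[(1E,3E,5S)-3,5-dimethylhepta-1,3-dien-1-yl]pyridine-4-carbonyl chloride | CC[C@H](C)/C=C(C)/C=C/c1cc(C(Cl)=O)c(cn1)C1=C(C)O[C@H](C(C)(C)C)O1 | intermediate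
16 | 2-diazo-1-{5-[(2S)-2-tert-butyl-5-methyl-1,3-dioxol-4-yl]-2-[(1E,3E,5S)-3,5-dimethylhepta-1,3-dien-1-yl]pyridin-4-yl}ethan-1-one | CC[C@H](C)/C=C(C)/C=C/c1cc(C(=O)C=[N+]=[N-])c(cn1)C1=C(C)O[C@H](C(C)(C)C)O1 | intermediate
17 | 2-{5-[(2S)-2-tert-butyl-5-methyl-1,3-dioxol-4-yl]-2-[(1E,3E,5S)-3,5-dimethylhepta-1,3-dien-1-yl]pyridin-4-yl}ethen-1-one (pyridylketene) | CC[C@H](C)/C=C(C)/C=C/c1cc(C=C=O)c(cn1)C1=C(C)O[C@H](C(C)(C)C)O1 | intermediate
18 | (7S)-7,8-[(R)-2,2-dimethylpropylidenedioxy]-7-methyl-3-[(1E,3E,5S)-3,5-dimethylhepta-1,3-dien-1-yl]isoquinolin-6(7H)-one (tert-butyl cis to the 7-methyl group) | CC[C@H](C)/C=C(C)/C=C/C1=CC2=CC(=O)[C@@]3(C)O[C@H](C(C)(C)C)OC3=C2C=N1 | intermediate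
19 | (7S)-5-chloro-7,8-[(R)-2,2-dimethylpropylidenedioxy]-7-methyl-3-[(1E,3E,5S)-3,5-dimethylhepta-1,3-dien-1-yl]isoquinolin-6(7H)-one | CC[C@H](C)/C=C(C)/C=C/C1=CC2=C(Cl)C(=O)[C@@]3(C)O[C@H](C(C)(C)C)OC3=C2C=N1 | intermediate
20 | 1,4-diiodobutane | ICCCCI | starting material
21 | 2,2'-(butane-1,4-diyl)bis{(7S)-5-chloro-7,8-[(R)-2,2-dimethylpropylidenedioxy]-7-methyl-6-oxo-3-[(1E,3E,5S)-3,5-dimethylhepta-1,3-dien-1-yl]-6,7-dihydroisoquinolin-2-ium} diiodide | CC[C@H](C)/C=C(C)/C=C/C1=CC2=C(Cl)C(=O)[C@@]3(C)O[C@H](C(C)(C)C)OC3=C2C=[N+]1CCCC[N+]1=CC2=C3O[C@@H](C(C)(C)C)O[C@]3(C)C(=O)C(Cl)=C2C=C1/C=C/C(C)=C/[C@@H](C)CC.[I-].[I-] | intermediate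
22 | 2,2'-(butane-1,4-diyl)bis{(7S)-5-chloro-7-hydroxy-7-methyl-3-[(1E,3E,5S)-3,5-dimethylhepta-1,3-dien-1-yl]isoquinoline-6,8(2H,7H)-dione} | CC[C@H](C)/C=C(C)/C=C/C1=CC2=C(Cl)C(=O)[C@@](C)(O)C(=O)C2=CN1CCCCN1C=C2C(=O)[C@](C)(O)C(=O)C(Cl)=C2C=C1/C=C/C(C)=C/[C@@H](C)CC | intermediate
23 | penazaphilone I, the 7,7'-di-O-acetate of 22 with (7S,7'S,13S,13'S) configuration | CC[C@H](C)/C=C(C)/C=C/C1=CC2=C(Cl)C(=O)[C@@](C)(OC(C)=O)C(=O)C2=CN1CCCCN1C=C2C(=O)[C@](C)(OC(C)=O)C(=O)C(Cl)=C2C=C1/C=C/C(C)=C/[C@@H](C)CC | target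

**Count and risks**

Total steps: 13. Longest linear sequence: 11 steps (steps 1–4 and 7–13); steps 5 and 6 form the side branch.

Steps most likely to fail:

1. Step 10. The pyridylketene may fail to close onto C7 because the pyridine must give up part of its aromaticity. A silver carbenoid may add to the dioxole alkene before rearrangement. Facial control by the tert-butyl group may be incomplete. Fallback with known chemistry, setting out from 3 and returning at 22: Horner–Wadsworth–Emmons olefination of 3 with diethyl [3-(trimethylsilyl)prop-2-yn-1-yl]phosphonate (LiN(SiMe3)2, THF) should give trimethyl[(3E,5E,7S)-5,7-dimethylnona-3,5-dien-1-yn-1-yl]silane F1. K2CO3 in MeOH removes the silyl group to give (3E,5E,7S)-5,7-dimethylnona-3,5-dien-1-yne F2. Sonogashira coupling (PdCl2(PPh3)2, CuI, Et3N, DMF) with the known 6-bromo-2,4-dihydroxy-3-methylbenzaldehyde gives the alkynylbenzaldehyde F3. Copper-mediated enantioselective oxidative dearomatisation ([Cu(MeCN)4]PF6, (−)-sparteine, O2, iPr2NEt, DMAP, CH2Cl2, −78 °C) followed by buffered cycloisomerisation should give the 7-hydroxyazaphilone F4. The ligand enantiomer is chosen from memory of the precedent (natural (+)-sclerotiorin is reported to need the (+)-sparteine surrogate), so it should be checked against the literature; F4 is 7R by the CIP rules but has the same spatial arrangement as C7 of the target. NCS gives the 5-chloroazaphilone F5, and condensation of two equivalents of F5 with butane-1,4-diamine gives 22.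

2. Step 12. Quaternisation at the nitrogen next to the dienyl group may be slow, alkylation may stop after one end, or the carbonyl oxygen O6 may be alkylated instead. Fallback setting out from 19 and returning at 22: mild acid hydrolysis of the acetal (AcOH, THF/H2O) gives the N–H vinylogous pyridone (7S)-5-chloro-7-hydroxy-7-methyl-3-[(1E,3E,5S)-3,5-dimethylhepta-1,3-dien-1-yl]isoquinoline-6,8(2H,7H)-dione F6. Its caesium salt (Cs2CO3, DMF) is then N-alkylated at both ends of 20, by analogy with the N-alkylation of 4-pyridones, to give 22.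

3. Step 7. The pyridylboronate next to the ester may protodeboronate, or the ketene acetal phosphate may hydrolyse before it couples. Fallback with reversed polarity, setting out from 11 and returning at 13: palladium-catalysed borylation of 11 (B2pin2, PdCl2(PPh3)2, PPh3, KOPh, PhMe, 50 °C) gives the dioxolylboronate 2-[(2R)-2-tert-butyl-5-methyl-1,3-dioxol-4-yl]-4,4,5,5-tetramethyl-1,3,2-dioxaborolane F7 (same spatial arrangement as 11; the descriptor changes with the substituent). Suzuki–Miyaura coupling of F7 with chloride 6 (Pd2(dba)3, SPhos, K3PO4, 1,4-dioxane/H2O, 80 °C) then gives 13.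

Further compounds
F1 | step 10 | trimethyl[(3E,5E,7S)-5,7-dimethylnona-3,5-dien-1-yn-1-yl]silane | CC[C@H](C)/C=C(C)/C=C/C#C[Si](C)(C)C
F2 | step 10 | (3E,5E,7S)-5,7-dimethylnona-3,5-dien-1-yne | CC[C@H](C)/C=C(C)/C=C/C#C
F3 | step 10 | 2,4-dihydroxy-3-methyl-6-[(3E,5E,7S)-5,7-dimethylnona-3,5-dien-1-yn-1-yl]benzaldehyde | CC[C@H](C)/C=C(C)/C=C/C#Cc1cc(O)c(C)c(O)c1C=O
F4 | step 10 | (7R)-7-hydroxy-7-methyl-3-[(1E,3E,5S)-3,5-dimethylhepta-1,3-dien-1-yl]-6H-isochromene-6,8(7H)-dione | CC[C@H](C)/C=C(C)/C=C/C1=CC2=CC(=O)[C@@](C)(O)C(=O)C2=CO1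
F5 | step 10 | (7S)-5-chloro-7-hydroxy-7-methyl-3-[(1E,3E,5S)-3,5-dimethylhepta-1,3-dien-1-yl]-6H-isochromene-6,8(7H)-dione | CC[C@H](C)/C=C(C)/C=C/C1=CC2=C(Cl)C(=O)[C@@](C)(O)C(=O)C2=CO1
F6 | step 12 | (7S)-5-chloro-7-hydroxy-7-methyl-3-[(1E,3E,5S)-3,5-dimethylhepta-1,3-dien-1-yl]isoquinoline-6,8(2H,7H)-dione | CC[C@H](C)/C=C(C)/C=C/C1=CC2=C(Cl)C(=O)[C@@](C)(O)C(=O)C2=CN1
F7 | step 7 | 2-[(2R)-2-tert-butyl-5-methyl-1,3-dioxol-4-yl]-4,4,5,5-tetramethyl-1,3,2-dioxaborolane | CC1=C(B2OC(C)(C)C(C)(C)O2)O[C@@H](C(C)(C)C)O1
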